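Thursday's run, with 1.41 equivalents of reagent, stood at 102 % of the substrate in target and isomer of the product together at 15.0 min, so we read the two products as holding the charge. Sunday's flask, the one asked about, has less reagent than substrate.

common to all: substrate 0.069 M
- Sunday's: reagent 0.0483 M (in portions, 4); the very flask that is asked about, followed so far; portions every 2.5 s
- Thursday's: reagent 0.097 M (in portions, 4); run made earlier; portions every 2.5 s
- flask: reagent 0.0483 M (in portions, 4); the portions of reagent follow each other after 2.5 s, the first at the start; time 25 min

- Sunday's (time / min: target / %, isomer of the product / %): 0.417: 0, 0.8; 1.33: 11.1, 5.9; 2.50: 20.5, 13.1; 4.00: 28.1, 22.8; 5.00: 31.5, 25.0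
- Thursday's (time / min: target / %, isomer of the product / %): 4.00: 41.2, 33.8; 8.00: 52.9, 42.0; 10.0: 54.9, 44.9; 15.0: 55.9, 46.4; 20.0: 55.8, 44.3

(standard deviation of a reading: 1 percentage point)

- why nothing more happens at 25 min, or that something still does (the reagent has run out first / forward and back rates have come level / all of the substrate has reacted / it is still moving)
- target at 25 min, in percent of the substrate charged
- isomer of the product at 25 min, in percent of the substrate charged

- the reaction counts as stopped when no species that holds the substrate changes by six tenths of a point or more over the second half of the time

We build Sunday's flask up one process at a time. First comes the main step alone, which we take as substrate and reagent consumed one for one. Reagent is then the limiting reagent, and the products stop at the ceiling 70.0 %, the charge of reagent divided by the charge of substrate. Will they get there in time? For a rate k·c_substrate·c_reagent with consumption one for one, ln(c_substrate/c_reagent) climbs in a straight line with time once the portions are in. Sunday's readings put it at 0.601 at 2.50 min and 1.17 at 5.00 min. That is a slope of 0.228 min⁻¹. Carried to 25 min, it leaves a gap to the ceiling of 0.0982 % of the substrate charged, less than the scatter of 1 percentage point. So we expect the reagent to be spent down to that 0.0982 %.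

Next comes the split. Thursday's last three readings give target a share of 55.1 % of the two products, and Sunday's reading at 5.00 min gives 55.8 %. Applied to the ceiling, this gives us target 38.6 % and isomer of the product 31.4 %.

Last comes the rest. Sunday's products hold 0.800 % at 0.417 min, which looks like a lag. We put nothing on it in our reckoning of the end.

The forecast says the reagent has run out first, with target 38.5 % and isomer of the product 31 %: “the reagent is essentially gone”. Our reckoning differs from it by 0.10 points in target and 0.40 points in isomer of the product.

The simulation gives the reagent has run out first, with target 38.7 % and isomer of the product 31.3 %.

    substrate + reagent → intermediate (k = 0.351 M⁻¹ s⁻¹)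
    intermediate → target (k = 0.00825 s⁻¹)
    target ⇌ isomer of the product (K = 0.810, k = 0.0642 s⁻¹)

The products reach the ceiling of 70.0 %, with 30 % of the substrate left over. The split comes from the undoing of isomer of the product into target: without that back step, this flask holds 70.0 % of isomer instead of 31.3 %. The neighbour with 0.12 M of substrate has a ceiling of 40.2 %, so the same share predicts target 22.2 % and isomer 18.0 %; that flask gives 22.2 % and 18.0 %.

The runs come from a simulation from invented constants; scatter was added.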